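## Retrosynthetic overview
1. The target is the O-to-para-C dehydro-dimer of (S)-curcuphenol. The diaryl ether C–O bond is therefore made last, by one aerobic copper-catalysed phenol coupling of two identical S units.
2. In (S)-curcuphenol the trisubstituted alkene is cut (Wittig). This leads back to a seven-membered aryl lactone that masks the phenol and the aldehyde at once.
3. The key cut is the benzylic C–CH2 bond together with the acyl–O bond of that lactone. It corresponds to a formal [4+3] of an o-quinone methide (acceptor carbon) with the homoenolate of acrolein, whose β-carbon is made nucleophilic by a chiral carbene. This step forms the C–C bond and sets the S centre.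
4. The quinone methide is released from a bench-stable sulfone, made in two steps from 2'-hydroxy-4'-methylacetophenone.
5. Both benzene rings are bought. The only ring formed is the oxepinone (step 3), and it is opened again in step 4.

Assumption: the sense of induction of the key annulation is not known for this substrate pair. The (5aR,10bS) precatalyst is written below; its commercial mirror image is used instead if the first run gives the R lactone.

## Route

Step 1
Reactants: 1 2'-hydroxy-4'-methylacetophenone
Product: 2 2-(1-hydroxyethyl)-5-methylphenol (racemic)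
Conditions: NaBH4 (1.0 equiv), MeOH, 0 °C → rt; aq NH4Cl
Reagents that add atoms: none
Why: Chemoselective borohydride reduction of the aryl ketone, giving a racemic carbinol on purpose because this centre becomes planar again in step 3.

Step 2
Reactants: 2 2-(1-hydroxyethyl)-5-methylphenol
Product: 3 5-methyl-2-[1-(4-methylbenzenesulfonyl)ethyl]phenol (racemic)
Conditions: p-TolSO2Na (1.5 equiv), HCO2H/H2O 1:1, rt, 16 h
Reagents that add atoms: sodium p-toluenesulfinate, Cc1ccc(cc1)S(=O)[O-].[Na+]
Why: Acid-promoted SN1-type substitution of the readily ionised o-hydroxybenzylic alcohol by the soft sulfur of the sulfinate gives a storable sulfone that sheds sulfinate under mild base, and its racemic centre is erased in step 3.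

Step 3 (key step)
Reactants: 3 5-methyl-2-[1-(4-methylbenzenesulfonyl)ethyl]phenol; 4 acrolein
Product: 7 (5S)-5,8-dimethyl-4,5-dihydro-1-benzoxepin-2(3H)-one, via o-quinone methide 5 (not isolated), via carbene-bound acrolein homoenolate 6 (not isolated)
Conditions: (5aR,10bS)-2-mesityl-5a,10b-dihydro-4H,6H-indeno[2,1-b][1,2,4]triazolo[4,3-d][1,4]oxazin-2-ium tetrafluoroborate (15 mol%), Cs2CO3 (1.5 equiv), 4 (2.5 equiv, freshly distilled, syringe pump over 8 h), 4 Å MS, toluene/THF 4:1, 0 °C
Reagents that add atoms: none
Why: Proposed new method: Cs2CO3 slowly eliminates sulfinate from 3 to give the (E)-quinone methide 5 while the chiral triazolylidene adds to acrolein and, after proton transfer, turns its normally electrophilic β-carbon into a nucleophile (homoenolate equivalent 6), so that two acceptor carbons are joined when 6 attacks the Re face of the exocyclic carbon of 5 inside the indane-shielded pocket (this sets the S benzylic centre), after which the phenoxide oxygen closes the lactone at the acyl carbon and releases the carbene; the closest known reaction type is the carbene-catalysed enantioselective formal [4+3] annulation of β-substituted enals with o-quinone methides to benzo-fused ε-lactones, and what is new is the pairing of unsubstituted acrolein with an alkyl-substituted quinone methide, in which the only stereocentre lies on the acceptor carbon.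

Step 4
Reactants: 7 (5S)-5,8-dimethyl-4,5-dihydro-1-benzoxepin-2(3H)-one; 8 isopropyltriphenylphosphonium iodide
Product: 11 (S)-curcuphenol [5-methyl-2-[(2S)-6-methylhept-5-en-2-yl]phenol], via aluminium lactolate 9 (not isolated), via hydroxy aldehyde 10 (not isolated)
Conditions: i-Bu2AlH (1.05 equiv), toluene, −78 °C, 1 h; then Ph3P=CMe2 [8 (3.5 equiv), KN(SiMe3)2 (3.4 equiv), THF, 0 °C], −78 °C → rt; aq potassium sodium tartrate
Reagents that add atoms: none
Why: One-pot partial lactone reduction and Wittig olefination, in which i-Bu2AlH adds once at −78 °C to give the aluminium lactolate 9, which on warming opens to aldehyde 10 in the presence of excess non-stabilised ylide, so the trisubstituted alkene is built and the phenol is unmasked while the benzylic centre, which is γ to the carbonyl and cannot enolise, keeps its S configuration.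

Step 5
Reactants: 11 (S)-curcuphenol (two molecules, one for each half)
Product: 13 5-methyl-4-{5-methyl-2-[(2S)-6-methylhept-5-en-2-yl]phenoxy}-2-[(2S)-6-methylhept-5-en-2-yl]phenol (CNP0354307.1), via quinol ether 12 (not isolated)
Conditions: (1,4,7-triisopropyl-1,4,7-triazacyclononane)CuCl2 (5 mol%), 2,6-diphenylpyridine (50 mol%), O2 (1 atm), toluene, 40 °C, stopped at about 40% conversion; recovered 11 recycled
Reagents that add atoms: none
Why: Aerobic copper-catalysed oxidative phenol coupling (Hay-type C–O coupling, the head-to-tail mode by which 2,5-dialkylphenols are polymerised), in which the bulky triamine cap keeps the phenoxyl radical on copper and shields its ring carbons so that its oxygen attacks the open para carbon of a second molecule of 11, the quinol ether 12 tautomerises to the phenol 13, the run is stopped early because 13 is itself oxidisable, and no stereocentre is touched, so two S units give the S,S ether.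

## Compound list
1 | 2'-hydroxy-4'-methylacetophenone | CC(=O)c1ccc(C)cc1O | starting material
2 | 2-(1-hydroxyethyl)-5-methylphenol (racemic) | CC(O)c1ccc(C)cc1O | intermediate
3 | 5-methyl-2-[1-(4-methylbenzenesulfonyl)ethyl]phenol (racemic) | CC(c1ccc(C)cc1O)S(=O)(=O)c1ccc(C)cc1 | intermediate
4 | acrolein (prop-2-enal) | C=CC=O | starting material
5 | (6E)-6-ethylidene-3-methylcyclohexa-2,4-dien-1-one (o-quinone methide, not isolated) | C/C=C1\C=CC(C)=CC1=O | intermediate
6 | extended Breslow intermediate (homoenolate equivalent, not isolated): 1-(triazolylidene)prop-2-en-1-ol from 4 and the (5aR,10bS) carbene of step 3 | C=CC(O)=C1N(c2c(C)cc(C)cc2C)N=C2CO[C@@H]3Cc4ccccc4[C@@H]3N12 | intermediate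
7 | (5S)-5,8-dimethyl-4,5-dihydro-1-benzoxepin-2(3H)-one | O=C1CC[C@H](C)c2ccc(C)cc2O1 | intermediate
8 | isopropyltriphenylphosphonium iodide | CC(C)[P+](c1ccccc1)(c1ccccc1)c1ccccc1.[I-] | starting material
9 | diisobutyl{[(5S)-5,8-dimethyl-2,3,4,5-tetrahydro-1-benzoxepin-2-yl]oxy}aluminium (C-2 epimers, not isolated) | CC(C)C[Al](CC(C)C)OC1CC[C@H](C)c2ccc(C)cc2O1 | intermediate
10 | (4S)-4-(2-hydroxy-4-methylphenyl)pentanal (in the flask as its aluminium phenoxide, not isolated) | O=CCC[C@H](C)c1ccc(C)cc1O | intermediate
11 | (S)-curcuphenol, 5-methyl-2-[(2S)-6-methylhept-5-en-2-yl]phenol | CC(C)=CCC[C@H](C)c1ccc(C)cc1O | intermediate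
12 | 5-methyl-4-{5-methyl-2-[(2S)-6-methylhept-5-en-2-yl]phenoxy}-2-[(2S)-6-methylhept-5-en-2-yl]cyclohexa-2,5-dien-1-one (C-4 epimers, not isolated) | CC(C)=CCC[C@H](C)C1=CC(Oc2cc(C)ccc2[C@@H](C)CCC=C(C)C)C(C)=CC1=O | intermediate
13 | 5-methyl-4-{5-methyl-2-[(2S)-6-methylhept-5-en-2-yl]phenoxy}-2-[(2S)-6-methylhept-5-en-2-yl]phenol (CNP0354307.1) | CC(C)=CCC[C@H](C)c1cc(Oc2cc(C)ccc2[C@@H](C)CCC=C(C)C)c(C)cc1O | target

## Totals and risks
Total step count: 5. Longest linear sequence: 5 (1 → 2 → 3 → 7 → 11 → 13).

**Most likely to fail, first: step 3.**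
- Acrolein can oligomerise, or be consumed by the carbene or by the released sulfinate.
- β-Protonation of 6 would divert the reaction to a [4+2] dihydrocoumarin.
- Quinone methide 5 can tautomerise to the vinylphenol.
- The ee is unproven and is measured on 7 by chiral HPLC. Two units are combined later, so residual R material ends up mainly in the S,R and R,S diastereomers. This raises the ee of 13 but lowers its dr.

Fallback, setting out from 2 and coming back at 7: the homoenolate is kept, but it is used as a metal reagent in a cross-coupling. Diol 2 is treated with acetyl bromide (2.5 equiv, CH2Cl2, 0 °C) to give racemic 2-(1-bromoethyl)-5-methylphenyl acetate F1. This undergoes an enantioconvergent Negishi coupling with the commercial zinc homoenolate BrZnCH2CH2CO2Et (NiBr2·diglyme, i-Pr-Pybox of the enantiomer that gives S, DMA, 0 °C) to give ethyl (4S)-4-(2-acetoxy-4-methylphenyl)pentanoate F2. Heating F2 with catalytic p-TsOH·H2O in toluene, while ethyl acetate distils off, closes the lactone 7.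

**Second: step 5.**
- Product 13 is easier to oxidise than 11, so trimers grow with conversion.
- Para–para and ortho–para C–C dimers compete.
- About 25–30% of 13 per pass is a realistic expectation.

Fallback, setting out from 7 and 11 and coming back at 13: the ether is made by a stepwise cross-coupling.
- Lactone 7 is iodinated para to the acyloxy oxygen (N-iodosuccinimide, CF3CO2H, rt, dark) to give (5S)-7-iodo-5,8-dimethyl-4,5-dihydro-1-benzoxepin-2(3H)-one F4.
- The conditions of step 4 take F4 through (4S)-4-(2-hydroxy-5-iodo-4-methylphenyl)pentanal F5 to 4-iodo-5-methyl-2-[(2S)-6-methylhept-5-en-2-yl]phenol F6.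
- NaH and MOMCl (THF/DMF, 0 °C) give its methoxymethyl ether F7.
- Ullmann-type coupling of F7 with 11 (CuI 10 mol%, picolinic acid 20 mol%, K3PO4, DMSO, 90 °C) gives the methoxymethyl ether of the target F8.
- Dilute HCl in MeOH at rt frees 13.

**Third: step 4.**
- An aryl lactolate can collapse early, which leads to over-reduction.
- The aluminium Lewis acid can tie up the ylide.

Fallback, setting out from 7 and coming back at 10 (now isolated) and then 11: the lactone is reduced fully with LiAlH4 (THF, 0 °C) to 2-[(2S)-5-hydroxypentan-2-yl]-5-methylphenol F3. Only the primary alcohol is then oxidised, with SO3·pyridine, DMSO and Et3N, to give 10. Aldehyde 10 is olefinated in a separate, aluminium-free flask with excess ylide from 8.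

## Further compounds
F1 | step 3 | 2-(1-bromoethyl)-5-methylphenyl acetate (racemic) | CC(Br)c1ccc(C)cc1OC(C)=O
F2 | step 3 | ethyl (4S)-4-(2-acetoxy-4-methylphenyl)pentanoate | CCOC(=O)CC[C@H](C)c1ccc(C)cc1OC(C)=O
F3 | step 4 | 2-[(2S)-5-hydroxypentan-2-yl]-5-methylphenol | OCCC[C@H](C)c1ccc(C)cc1O
F4 | step 5 | (5S)-7-iodo-5,8-dimethyl-4,5-dihydro-1-benzoxepin-2(3H)-one | O=C1CC[C@H](C)c2cc(I)c(C)cc2O1
F5 | step 5 | (4S)-4-(2-hydroxy-5-iodo-4-methylphenyl)pentanal | O=CCC[C@H](C)c1cc(I)c(C)cc1O
F6 | step 5 | 4-iodo-5-methyl-2-[(2S)-6-methylhept-5-en-2-yl]phenol | CC(C)=CCC[C@H](C)c1cc(I)c(C)cc1O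
F7 | step 5 | 1-iodo-4-(methoxymethoxy)-2-methyl-5-[(2S)-6-methylhept-5-en-2-yl]benzene | CC(C)=CCC[C@H](C)c1cc(I)c(C)cc1OCOC
F8 | step 5 | methoxymethyl ether of the target | CC(C)=CCC[C@H](C)c1cc(Oc2cc(C)ccc2[C@@H](C)CCC=C(C)C)c(C)cc1OCOC
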